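**Plan**

- Retrosynthesis: first the O–CH3 bond of the ring A phenol (protecting group), then both C=C bonds of the isopropylidene ends (twofold Wittig), then both aryl–C(benzylic) bonds together, then the two C–B bonds, and last the diaryl ether C–O bond.
- Enabling feature: in ring A the carbon ortho to the phenol oxygen, and in ring B the carbon ortho to the ether oxygen, each carries a CH(CH3) stereocentre followed by CH2–CH2 and a fourth chain carbon. This is the imprint of aryl addition to C4 of (E)-pent-3-en-1-ol with palladium migration to C1.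
- Forward: no ring is formed. The diaryl ether is made by SNAr, ring A is brominated, the nitro group is turned into the ring B bromine, both bromines become B(OH)2, both C5 chains are attached in one operation, each is extended by C3, and the methyl ether is removed last.
- Stereochemistry: both (S) centres arise in the key step by face selection under the chiral pyridine-oxazoline ligand on palladium, independently at each ring. No later step touches a benzylic C–H.

Key step: step 6

Remark: the (S)-configured ligand is assumed, by the accepted model for (E)-alkenols, to deliver aryl to the face that gives the (S) benzylic centre; its mirror-image ligand would be used if the sense proved opposite. (E)-Pent-3-en-1-ol is taken as commercial in geometrically pure form.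

**Route**

Step 1
Reactants: 1 4-methoxy-2-methylphenol; 2 3-fluoro-4-nitrotoluene
Product: 3 4-methoxy-2-methyl-1-(5-methyl-2-nitrophenoxy)benzene
Conditions: K2CO3, DMF, 80 °C
Reagents that add atoms: none
Why: Nucleophilic aromatic substitution (SNAr): the phenoxide of 1 displaces the fluoride activated by the ortho nitro group, which places the ether oxygen ortho to the future C–B carbon of ring B and meta to its methyl group.

Step 2
Reactants: 3 4-methoxy-2-methyl-1-(5-methyl-2-nitrophenoxy)benzene
Product: 4 1-bromo-2-methoxy-4-methyl-5-(5-methyl-2-nitrophenoxy)benzene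
Conditions: NBS, MeCN, 40 °C, dark
Reagents that add atoms: N-bromosuccinimide, O=C1CCC(=O)N1Br
Why: Electrophilic aromatic bromination: the nitro group deactivates ring B, and on ring A the methoxy group directs ortho, the position para to the methyl group being favoured over the one flanked by methyl and methoxy.

Step 3
Reactants: 4 1-bromo-2-methoxy-4-methyl-5-(5-methyl-2-nitrophenoxy)benzene
Product: 5 2-(5-bromo-4-methoxy-2-methylphenoxy)-4-methylaniline
Conditions: H2 (1 atm), sulfided 5% Pt/C, EtOAc, rt
Reagents that add atoms: none
Why: Catalytic hydrogenation of a nitroarene over sulfided platinum should give the aniline while leaving the aryl bromide and the diaryl ether intact.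

Step 4
Reactants: 5 2-(5-bromo-4-methoxy-2-methylphenoxy)-4-methylaniline
Product: 7 1-bromo-5-(2-bromo-5-methylphenoxy)-2-methoxy-4-methylbenzene, via arenediazonium bromide 6 (not isolated)
Conditions: NaNO2, 48% aq HBr, MeCN/H2O, 0 °C; then CuBr (0.3 equiv), 48% aq HBr, 60 °C
Reagents that add atoms: hydrogen bromide, Br
Why: Sandmeyer bromination: diazotisation followed by copper-mediated radical substitution puts bromine on the ring B carbon that carried nitrogen, the high bromide concentration being chosen to outrun cyclisation of the aryl radical onto ring A.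

Step 5
Reactants: 7 1-bromo-5-(2-bromo-5-methylphenoxy)-2-methoxy-4-methylbenzene
Product: 9 [5-(2-borono-5-methylphenoxy)-2-methoxy-4-methylphenyl]boronic acid, via dilithium bis(triisopropoxyborate) 8 (not isolated)
Conditions: B(OiPr)3 (3 equiv), n-BuLi (2.4 equiv), THF/toluene, −78 °C to −20 °C; then 2 M aq HCl, rt
Reagents that add atoms: triisopropyl borate, CC(C)OB(OC(C)C)OC(C)C; water, O
Why: Twofold lithium–bromine exchange with in situ borate trapping: exchange at each aryl bromide is faster than attack of n-BuLi on B(OiPr)3 at low temperature, each aryllithium is captured at once as its ate complex, and acid hydrolysis should release both boronic acids.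

Step 6
Reactants: 9 [5-(2-borono-5-methylphenoxy)-2-methoxy-4-methylphenyl]boronic acid; 10 (E)-pent-3-en-1-ol
Product: 13 (4S)-4-[2-methoxy-4-methyl-5-[5-methyl-2-[(2S)-5-oxopentan-2-yl]phenoxy]phenyl]pentanal, via ring A monoaldehyde 11 (not isolated), via ring B monoaldehyde 12 (not isolated)
Conditions: Pd(MeCN)2(OTs)2 (12 mol%), (S)-4-tert-butyl-2-[5-(trifluoromethyl)pyridin-2-yl]-4,5-dihydrooxazole (26 mol%), Cu(OTf)2 (12 mol%), 3 Å MS, O2 (1 atm), DMF, rt; 10 (6 equiv), 9 added over 6 h
Reagents that add atoms: none
Why: Each arylboronic acid transmetalates to the cationic divalent palladium complex of the pyridine-oxazoline ligand, the aryl–palladium bond adds syn across the (E)-alkene with aryl at C4, and repeated β-hydride elimination and reinsertion move palladium to C1, where the alcohol is oxidised to the aldehyde and zerovalent palladium is released and returned to the divalent state by Cu(OTf)2 and O2. The closest known reaction is the enantioselective redox-relay oxidative Heck arylation of acyclic alkenols with arylboronic acids, applied here twice to one diaryl ether. No ring is closed. Each benzylic stereocentre is set in its own migratory insertion by the tert-butyl-bearing oxazoline of the (S)-ligand, which selects the alkene face, so a wrong-face event shows up as a diastereomer and not as the enantiomer. The step needs site selectivity for aryl at C4 over C3, which the inductive pull of the hydroxyl group on the nearer alkene carbon secures by directing palladium to C3. The alkenol is used in excess and 9 is added slowly because the bis(boronic acid) is the limiting, homocoupling-prone partner.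

Step 7
Reactants: 13 (4S)-4-[2-methoxy-4-methyl-5-[5-methyl-2-[(2S)-5-oxopentan-2-yl]phenoxy]phenyl]pentanal; 14 isopropyltriphenylphosphonium iodide
Product: 16 1-methoxy-5-methyl-4-[5-methyl-2-[(2S)-6-methylhept-5-en-2-yl]phenoxy]-2-[(2S)-6-methylhept-5-en-2-yl]benzene, via isopropylidenetriphenylphosphorane 15 (not isolated)
Conditions: 14 (3 equiv), n-BuLi, THF, 0 °C; then 13, −78 °C to rt
Reagents that add atoms: none
Why: Twofold Wittig olefination: the non-stabilised isopropylidene ylide should convert both unhindered aldehydes into trisubstituted alkenes, with no alkene geometry to control and the γ-stereocentres out of reach of the base.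

Step 8
Reactants: 16 1-methoxy-5-methyl-4-[5-methyl-2-[(2S)-6-methylhept-5-en-2-yl]phenoxy]-2-[(2S)-6-methylhept-5-en-2-yl]benzene
Product: 17 5-methyl-4-[5-methyl-2-[(2S)-6-methylhept-5-en-2-yl]phenoxy]-2-[(2S)-6-methylhept-5-en-2-yl]phenol
Conditions: NaSEt, DMF, 140 °C, under argon; then 1 M aq HCl work-up
Reagents that add atoms: none
Why: SN2 demethylation of an aryl methyl ether by thiolate: ethanethiolate attacks the methyl carbon, while the unactivated diaryl ether, the alkenes and the non-acidic benzylic centres should be unaffected, and no acid meets the alkenes beyond a cold aqueous quench.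

**Compound list**

1 | 4-methoxy-2-methylphenol | COc1ccc(O)c(C)c1 | starting material
2 | 3-fluoro-4-nitrotoluene (2-fluoro-4-methyl-1-nitrobenzene) | Cc1ccc([N+](=O)[O-])c(F)c1 | starting material
3 | 4-methoxy-2-methyl-1-(5-methyl-2-nitrophenoxy)benzene | COc1ccc(Oc2cc(C)ccc2[N+](=O)[O-])c(C)c1 | intermediate
4 | 1-bromo-2-methoxy-4-methyl-5-(5-methyl-2-nitrophenoxy)benzene | COc1cc(C)c(Oc2cc(C)ccc2[N+](=O)[O-])cc1Br | intermediate
5 | 2-(5-bromo-4-methoxy-2-methylphenoxy)-4-methylaniline | COc1cc(C)c(Oc2cc(C)ccc2N)cc1Br | intermediate
6 | 2-(5-bromo-4-methoxy-2-methylphenoxy)-4-methylbenzenediazonium bromide | COc1cc(C)c(Oc2cc(C)ccc2[N+]#N)cc1Br.[Br-] | intermediate (not isolated)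
7 | 1-bromo-5-(2-bromo-5-methylphenoxy)-2-methoxy-4-methylbenzene | COc1cc(C)c(Oc2cc(C)ccc2Br)cc1Br | intermediate
8 | dilithium bis(triisopropoxyborate) of the diaryl ether (boron at both former C–Br carbons) | COc1cc(C)c(Oc2cc(C)ccc2[B-](OC(C)C)(OC(C)C)OC(C)C)cc1[B-](OC(C)C)(OC(C)C)OC(C)C.[Li+].[Li+] | intermediate (not isolated)
9 | [5-(2-borono-5-methylphenoxy)-2-methoxy-4-methylphenyl]boronic acid | COc1cc(C)c(Oc2cc(C)ccc2B(O)O)cc1B(O)O | intermediate
10 | (E)-pent-3-en-1-ol | C/C=C/CCO | starting material
11 | [2-[4-methoxy-2-methyl-5-[(2S)-5-oxopentan-2-yl]phenoxy]-4-methylphenyl]boronic acid (ring A arylated) | O=CCC[C@H](C)c1cc(Oc2cc(C)ccc2B(O)O)c(C)cc1OC | intermediate (not isolated)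
12 | [2-methoxy-4-methyl-5-[5-methyl-2-[(2S)-5-oxopentan-2-yl]phenoxy]phenyl]boronic acid (ring B arylated) | COc1cc(C)c(Oc2cc(C)ccc2[C@@H](C)CCC=O)cc1B(O)O | intermediate (not isolated)
13 | (4S)-4-[2-methoxy-4-methyl-5-[5-methyl-2-[(2S)-5-oxopentan-2-yl]phenoxy]phenyl]pentanal | O=CCC[C@H](C)c1cc(Oc2cc(C)ccc2[C@@H](C)CCC=O)c(C)cc1OC | intermediate
14 | isopropyltriphenylphosphonium iodide | CC(C)[P+](c1ccccc1)(c1ccccc1)c1ccccc1.[I-] | starting material
15 | isopropylidenetriphenylphosphorane | CC(C)=P(c1ccccc1)(c1ccccc1)c1ccccc1 | intermediate (not isolated)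
16 | 1-methoxy-5-methyl-4-[5-methyl-2-[(2S)-6-methylhept-5-en-2-yl]phenoxy]-2-[(2S)-6-methylhept-5-en-2-yl]benzene | CC(C)=CCC[C@H](C)c1cc(Oc2cc(C)ccc2[C@@H](C)CCC=C(C)C)c(C)cc1OC | intermediate
17 | 5-methyl-4-[5-methyl-2-[(2S)-6-methylhept-5-en-2-yl]phenoxy]-2-[(2S)-6-methylhept-5-en-2-yl]phenol | CC(C)=CCC[C@H](C)c1cc(Oc2cc(C)ccc2[C@@H](C)CCC=C(C)C)c(C)cc1O | target

Total steps: 8. Longest linear sequence: 8 steps (1 to 17).

**Steps most likely to fail**

Step 6. Site selectivity in the migratory insertion may erode on the two electron-rich rings, with aryl delivered to C3 instead of C4 at one or both sites. Homocoupling or protodeboronation of the limiting bis(boronic acid) may add to the loss. The fallback sets out from 9 and fixes the site by the polarisation of an acceptor instead of by chain walking. A twofold Hayashi–Miyaura conjugate addition to isopropyl (E)-crotonate with [Rh(OH)((R)-BINAP)]2 in dioxane/water at 50 °C should give diisopropyl bis[(S)-3-arylbutanoate] diester F1. Reduction with LiAlH4 in THF gives the bis(3-arylbutan-1-ol) diol F2. I2, PPh3 and imidazole in CH2Cl2 give the bis(primary iodide) diiodide F3. Coupling with (2-methylprop-1-enyl)magnesium bromide under catalytic Li2CuCl4 in THF at −20 °C returns to the route at 16.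

Step 5. The second lithium–bromine exchange may stay incomplete, or an aryllithium may be protonated before capture, leaving monoboronic acids that are hard to separate. The fallback sets out from 7 and replaces organolithium chemistry by palladium catalysis. Twofold Miyaura borylation (B2pin2, Pd(dppf)Cl2, KOAc, dioxane, 90 °C) gives the bis(pinacol boronate) F4. Oxidative cleavage of the pinacol esters with NaIO4 and NH4OAc in acetone/water returns to the route at 9.

Step 4. The ring B aryl radical may cyclise onto the free ortho position of ring A (dibenzofuran formation), or hydrodediazoniation may compete with bromine transfer. The fallback sets out from 1 and avoids the diazonium salt by bringing the ring B bromine in with the coupling partner. Ullmann ether synthesis with 1-bromo-2-iodo-4-methylbenzene (CuI, picolinic acid, K3PO4, DMSO, 80 °C), selective for the C–I bond, gives 1-(2-bromo-5-methylphenoxy)-4-methoxy-2-methylbenzene F5. Bromination with NBS in MeCN on the more electron-rich ring A returns to the route at 7.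

**Further compounds**

F1 | step 6 | diisopropyl bis[(S)-3-arylbutanoate] diester: propan-2-yl (3S)-3-[2-methoxy-4-methyl-5-[5-methyl-2-[(2S)-4-oxo-4-(propan-2-yloxy)butan-2-yl]phenoxy]phenyl]butanoate | CC(C)OC(=O)C[C@H](C)c1cc(Oc2cc(C)ccc2[C@@H](C)CC(=O)OC(C)C)c(C)cc1OC
F2 | step 6 | bis(3-arylbutan-1-ol) diol: (3S)-3-[2-[5-[(2S)-4-hydroxybutan-2-yl]-4-methoxy-2-methylphenoxy]-4-methylphenyl]butan-1-ol | OCC[C@H](C)c1cc(Oc2cc(C)ccc2[C@@H](C)CCO)c(C)cc1OC
F3 | step 6 | bis(primary iodide) diiodide: 1-[(2S)-4-iodobutan-2-yl]-5-[2-[(2S)-4-iodobutan-2-yl]-5-methylphenoxy]-2-methoxy-4-methylbenzene | ICC[C@H](C)c1cc(Oc2cc(C)ccc2[C@@H](C)CCI)c(C)cc1OC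
F4 | step 5 | bis(pinacol boronate) of the diaryl ether | COc1cc(C)c(Oc2cc(C)ccc2B3OC(C)(C)C(C)(C)O3)cc1B4OC(C)(C)C(C)(C)O4
F5 | step 4 | 1-(2-bromo-5-methylphenoxy)-4-methoxy-2-methylbenzene | COc1ccc(Oc2cc(C)ccc2Br)c(C)c1
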